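**Assumption:** lehualide A has no stereocentres, so "single enantiomer" is taken to mean the single (2E,6Z,9E) geometric isomer. Prenylbenzene is taken as a catalogue item.

## Retrosynthetic overview

1. The pyrone–chain bond is cut at C1'–C2' (sp3–sp2) rather than by olefination or pyrone allylation. It is formed by Zr-catalysed methylalumination of dienyne 7 and Pd-catalysed coupling with 6-(bromomethyl)pyrone 15, which also sets the 2E olefin.
2. The 6Z olefin, the skipped diene and the C4' alcohol handle come from one three-component step: 1,2-metallate rearrangement and ring opening of 5-lithio-2,3-dihydrofuran with a methyl cuprate, trapped with allylic bromide 3.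
3. The 9E olefin comes from E-selective SeO2 oxidation of prenylbenzene.
4. Rings: the phenyl ring is bought and the dihydrofuran ring is sacrificial (opened in step 3). The only ring built is the 2-pyranone, by lactonisation of an acyclic 3,5-diketoester (step 8), before fragment union.

## Route

**Step 1**
Reactants: 1, (3-methylbut-2-en-1-yl)benzene (prenylbenzene)
Product: 2, (2E)-2-methyl-4-phenylbut-2-en-1-ol
Conditions: SeO2 (0.5 equiv), t-BuOOH, salicylic acid (cat.), CH2Cl2, rt; then NaBH4, MeOH, 0 °C
Reagents that add atoms: selenium dioxide, O=[Se]=O (t-BuOOH, CC(C)(C)OO, is the terminal oxidant)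
Why: Riley allylic oxidation (ene then [2,3]-shift) oxidises only the methyl trans to the chain on the more substituted alkene carbon, setting the 9E olefin; the benzylic CH2 sits on the less substituted carbon and is not attacked, and NaBH4 returns any enal to the alcohol.

**Step 2**
Reactants: 2, (2E)-2-methyl-4-phenylbut-2-en-1-ol
Product: 3, [(2E)-4-bromo-3-methylbut-2-en-1-yl]benzene
Conditions: CBr4, PPh3, CH2Cl2, 0 °C; use cold and at once
Reagents that add atoms: carbon tetrabromide, BrC(Br)(Br)Br
Why: Appel bromination of a primary allylic alcohol is a direct SN2 displacement without allylic transposition, so the E geometry is kept.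

**Step 3 (key step)**
Reactants: 4, 2,3-dihydrofuran (2 equiv); 3, [(2E)-4-bromo-3-methylbut-2-en-1-yl]benzene (1 equiv)
Product: 5, (3Z,6E)-4,6-dimethyl-8-phenylocta-3,6-dien-1-ol
Conditions: 4, t-BuLi, THF–pentane, −78→0 °C; add to Me2CuLi (MeLi, CuBr·SMe2), Et2O–Me2S, −40 °C→rt, 1 h; then 3, −78→0 °C; aq. NH4Cl/NH3
Reagents that add atoms: methyllithium, C[Li]
Why: Kocienski 1,2-metallate rearrangement: methyl migrates from copper to the α-alkoxyalkenyl carbon with inversion as the ring C–O bond opens, leaving copper cis to the CH2CH2O– chain; SN2 allylation of this alkenylcuprate with retention then places C8' cis to C5' (6Z), with alkenyl transferring in preference to the residual methyl ligand.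

**Step 4**
Reactants: 5, (3Z,6E)-4,6-dimethyl-8-phenylocta-3,6-dien-1-ol
Product: 6, [(2E,5Z)-8-iodo-3,5-dimethylocta-2,5-dien-1-yl]benzene
Conditions: I2, PPh3, imidazole, CH2Cl2, 0 °C→rt
Reagents that add atoms: iodine, II
Why: Appel-type iodination of a primary alcohol under neutral conditions leaves the acid-sensitive skipped diene untouched.

**Step 5**
Reactants: 6, [(2E,5Z)-8-iodo-3,5-dimethylocta-2,5-dien-1-yl]benzene
Product: 7, [(2E,5Z)-3,5-dimethyldeca-2,5-dien-9-yn-1-yl]benzene
Conditions: LiC≡CH·H2NCH2CH2NH2 (3 equiv), DMSO, rt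
Reagents that add atoms: lithium acetylide (ethylenediamine complex), [Li]C#C
Why: SN2 alkylation of acetylide by a primary iodide in DMSO; acetylide is too weak a base to deprotonate the bis-allylic or benzylic–allylic CH2 groups, so both olefins keep their position and geometry.

**Step 6**
Reactants: 8, methyl methoxyacetate (2.1 equiv); 9, propanoyl chloride (1 equiv)
Product: 10, methyl 2-methoxy-3-oxopentanoate
Conditions: LDA (2.1 equiv), THF, −78 °C; then 9, −78→0 °C; aq. NH4Cl
Reagents that add atoms: none
Why: Crossed Claisen C-acylation of the α-alkoxy ester lithium enolate; the second equivalent of enolate absorbs the acidic β-ketoester proton.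

**Step 7**
Reactants: 10, methyl 2-methoxy-3-oxopentanoate; 11, N-methoxy-N-methylacetamide
Product: 12, methyl 2-methoxy-4-methyl-3,5-dioxohexanoate (tautomer/diastereomer mixture)
Conditions: LDA (2.2 equiv), THF, −78→0 °C; then 11, −78→−20 °C; AcOH quench
Reagents that add atoms: none
Why: The β-ketoester dianion reacts at its more nucleophilic γ-carbon (C4), and the chelated Weinreb tetrahedral intermediate prevents over-addition and proton-transfer quenching.

**Step 8**
Reactants: 12, methyl 2-methoxy-4-methyl-3,5-dioxohexanoate
Product: 13, 4-hydroxy-3-methoxy-5,6-dimethyl-2H-pyran-2-one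
Conditions: DBU, PhMe, 80 °C; 1 M HCl work-up
Reagents that add atoms: none
Why: Base-mediated enol-lactonisation of a 3,5-diketoester (C5 enol oxygen onto the ester, loss of MeOH) is the standard 4-hydroxy-2-pyranone ring synthesis.

**Step 9**
Reactants: 13, 4-hydroxy-3-methoxy-5,6-dimethyl-2H-pyran-2-one
Product: 14, 3-methoxy-5,6-dimethyl-4-[(triisopropylsilyl)oxy]-2H-pyran-2-one
Conditions: TIPSOTf, 2,6-lutidine, CH2Cl2, 0 °C
Reagents that add atoms: triisopropylsilyl triflate, CC(C)[Si](C(C)C)(C(C)C)OS(=O)(=O)C(F)(F)F
Why: O-silylation masks the acidic vinylogous acid as a bulky, fluoride-labile vinylogous silyl ester; any 2-O-silyl isomer would converge on the same product at desilylation.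

**Step 10**
Reactants: 14, 3-methoxy-5,6-dimethyl-4-[(triisopropylsilyl)oxy]-2H-pyran-2-one
Product: 15, 6-(bromomethyl)-3-methoxy-5-methyl-4-[(triisopropylsilyl)oxy]-2H-pyran-2-one
Conditions: NBS (1.05 equiv), AIBN (cat.), PhCF3, 85 °C
Reagents that add atoms: N-bromosuccinimide, O=C1CCC(=O)N1Br
Why: Wohl–Ziegler bromination favours the 6-methyl because its radical is delocalised through the whole pyranone to the carbonyl, whereas the 5-methyl radical is cross-conjugated; C3 and C5 are blocked against ring bromination.

**Step 11 (key step)**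
Reactants: 7, [(2E,5Z)-3,5-dimethyldeca-2,5-dien-9-yn-1-yl]benzene (1.2 equiv); 15, 6-(bromomethyl)-3-methoxy-5-methyl-4-[(triisopropylsilyl)oxy]-2H-pyran-2-one (1 equiv)
Product: 16, 3-methoxy-5-methyl-6-[(2E,6Z,9E)-3,7,9-trimethyl-11-phenylundeca-2,6,9-trien-1-yl]-4-[(triisopropylsilyl)oxy]-2H-pyran-2-one
Conditions: 7, Me3Al (2.5 equiv), Cp2ZrCl2 (20 mol %), CH2Cl2, 0 °C→rt; evaporate excess Me3Al; THF; then 15, Pd(PPh3)4 (5 mol %), 0 °C→rt
Reagents that add atoms: trimethylaluminium, C[Al](C)C
Why: Negishi Zr-catalysed syn-methylalumination of the terminal alkyne (trisubstituted alkenes are inert) gives the (E)-alkenylalane, and Pd-catalysed alkenyl–benzyl-type coupling with retention at the exocyclic CH2 of the heteroarylmethyl bromide sets the 2E olefin as the C1'–C2' bond forms.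

**Step 12**
Reactants: 16, the TIPS-protected coupling product
Product: 17, lehualide A, 4-hydroxy-3-methoxy-5-methyl-6-[(2E,6Z,9E)-3,7,9-trimethyl-11-phenylundeca-2,6,9-trien-1-yl]-2H-pyran-2-one
Conditions: TBAF, AcOH, THF, 0 °C; pH 3 work-up
Reagents that add atoms: none
Why: Buffered fluoride cleaves the vinylogous silyl ester without acid or base strong enough to isomerise or cyclise the skipped triene.

## Compound list

1 | (3-methylbut-2-en-1-yl)benzene | CC(C)=CCc1ccccc1 | starting material
2 | (2E)-2-methyl-4-phenylbut-2-en-1-ol | OC/C(C)=C/Cc1ccccc1 | intermediate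
3 | [(2E)-4-bromo-3-methylbut-2-en-1-yl]benzene | BrC/C(C)=C/Cc1ccccc1 | intermediate
4 | 2,3-dihydrofuran | C1=COCC1 | starting material
5 | (3Z,6E)-4,6-dimethyl-8-phenylocta-3,6-dien-1-ol | OCC/C=C(/C)C/C(C)=C/Cc1ccccc1 | intermediate
6 | [(2E,5Z)-8-iodo-3,5-dimethylocta-2,5-dien-1-yl]benzene | ICC/C=C(/C)C/C(C)=C/Cc1ccccc1 | intermediate
7 | [(2E,5Z)-3,5-dimethyldeca-2,5-dien-9-yn-1-yl]benzene | C#CCC/C=C(/C)C/C(C)=C/Cc1ccccc1 | intermediate
8 | methyl methoxyacetate | COCC(=O)OC | starting material
9 | propanoyl chloride | CCC(=O)Cl | starting material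
10 | methyl 2-methoxy-3-oxopentanoate | CCC(=O)C(OC)C(=O)OC | intermediate
11 | N-methoxy-N-methylacetamide | CC(=O)N(C)OC | starting material
12 | methyl 2-methoxy-4-methyl-3,5-dioxohexanoate | CC(=O)C(C)C(=O)C(OC)C(=O)OC | intermediate
13 | 4-hydroxy-3-methoxy-5,6-dimethyl-2H-pyran-2-one | COc1c(O)c(C)c(C)oc1=O | intermediate
14 | 3-methoxy-5,6-dimethyl-4-[(triisopropylsilyl)oxy]-2H-pyran-2-one | COc1c(O[Si](C(C)C)(C(C)C)C(C)C)c(C)c(C)oc1=O | intermediate
15 | 6-(bromomethyl)-3-methoxy-5-methyl-4-[(triisopropylsilyl)oxy]-2H-pyran-2-one | COc1c(O[Si](C(C)C)(C(C)C)C(C)C)c(C)c(CBr)oc1=O | intermediate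
16 | 3-methoxy-5-methyl-6-[(2E,6Z,9E)-3,7,9-trimethyl-11-phenylundeca-2,6,9-trien-1-yl]-4-[(triisopropylsilyl)oxy]-2H-pyran-2-one | COc1c(O[Si](C(C)C)(C(C)C)C(C)C)c(C)c(C/C=C(\C)CC/C=C(/C)C/C(C)=C/Cc2ccccc2)oc1=O | intermediate
17 | lehualide A | COc1c(O)c(C)c(C/C=C(\C)CC/C=C(/C)C/C(C)=C/Cc2ccccc2)oc1=O | target

## Step count

- Total steps: 12
- Longest linear sequence: 7 (steps 1, 2, 3, 4, 5, 11, 12; the pyrone branch, steps 6–10 then 11 and 12, is also 7)

## Three steps most likely to fail, with fallbacks

1. **Step 3 (metallate rearrangement and allylation).** Methyl may migrate sluggishly, and the cuprate may give SN2' product or transfer methyl to bromide 3. Fallback: drop the three-component step. Make the Z-vinyl iodide by Wittig olefination of 3-(TBSO)propanal with Ph3P=C(I)CH3, convert it by I→Li→Zn exchange to the alkenylzinc, and couple with 3 under Pd(0) (Negishi alkenyl–allyl coupling); desilylation then gives 5.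

2. **Step 11 (carboalumination and coupling to the bromomethylpyrone).** The pyranone or its silyl group may not survive the alane, or the electrophile may homocouple or be methylated. Fallback: build the pyrone last. Convert the alkenylalane to its ate complex (n-BuLi) and open ethylene oxide to give the E-homoallylic alcohol, oxidise it to the β,γ-unsaturated acid, condense its acyl imidazolide with the dianion of 10, and close the ring with DBU. This needs no pyrone protecting group.

3. **Step 10 (radical bromination).** Selectivity for the 6-methyl over the 5-methyl, and survival of the silyl enol ether, are not assured. Fallback: carry the C6 substituent oxygenated from the start. Acylate the dianion of 10 with BnOCH2C(O)N(OMe)Me instead of 11, cyclise, silylate, hydrogenolyse the benzyl ether (no alkenes are present at that stage), and convert the alcohol to bromide 15 with CBr4/PPh3.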